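## Analysis of the target

Target 11 is an unbranched diarylnonanoid. C1 of a nine-carbon chain is a ketone carbon bonded to a 2,6-dihydroxyphenyl ring (ring A), C2 to C9 are eight methylene groups, and C9 is the benzylic carbon of a 4-hydroxy-3-methoxyphenyl ring (ring B). There is no stereocentre and no ring other than the two benzene rings, so the task is one of connectivity, regiochemistry and functional-group compatibility. The sensitive groups are three free phenols, a methyl ether on ring B that must outlast every deprotection, and an aryl ketone that must not be reduced or hydrogenolysed. The first difficulty is that the acyl group sits between the two oxygens of ring A, where direct acylation of resorcinol does not go (it goes para to one oxygen). The second is that the eight-methylene tether must be assembled to exact length, and the one methylated phenol is best bought with its methyl group in place. The strategy rests on the C8–C9 bond beside ring B: written as a C8=C9 double bond, C9 and ring B form the arylpropenyl unit of isoeugenol 7, which is commercial and already carries the 4-hydroxy-3-methoxy pattern. The remainder, C1 to C8 with ring A, then becomes a terminal alkene.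

## Retrosynthetic reasoning

**11 to 9.** No skeletal bond is cut. Target 11 is traced back to the tris-benzyl ether 9 with a C8=C9 double bond. In the forward sense one heterogeneous hydrogenation saturates the alkene (passing through the saturated ether 10) and removes all three benzyl groups. This gives an alkene retron at C8=C9 and phenol protection that needs no deprotection step of its own.

**9 to 6 and 8.** The C8=C9 double bond is cut in a cross-metathesis sense, giving terminal alkene 6 (C1 to C8 plus one extruded carbon, with ring A) and propenylarene 8 (C9 with ring B).
- A double bond anywhere between C2 and C7 would pair two terminal alkenes of the same class, which couple statistically. At C8=C9 a conjugated 1,2-disubstituted styrenyl alkene meets an unhindered terminal alkene, so the pairing is biased towards the cross product.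
- Cutting the C9–ring B single bond would need an sp2–sp3 coupling of an alkylmetal that tolerates the ketone.
- The forward reaction has to join the two alkenes with loss of a volatile three-carbon olefin and without moving the double bond of 6 along the chain.

**8 to 7.** The benzyl ether of 8 is removed on paper to give isoeugenol 7. The benzyl group matches those on ring A, so one final operation clears all three.

**6 to 5, then to 2 and 4.** Ketone 6 comes from carbinol 5 by oxidation. Carbinol 5 is cut at C1–C2 into aldehyde 2 and Grignard reagent 4, made from bromide 3.
- The cut is at C1–C2 and not at the C1–ring A bond because the formyl carbon of 2 already sits between the two oxygens, so the regiochemistry of ring A is bought.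
- Acylation of a ring A arene would go to the wrong position, and an aryl-anion route would expose the benzylic ether protons to strong base.
- The forward reactions must add a primary alkylmagnesium to a hindered, non-enolisable aldehyde and then raise the oxidation level without touching the terminal alkene.

**2 to 1.** Both phenols of 1 are benzylated. This shields them from the organomagnesium and ties their release to the final hydrogenation.

## Alternatives that were turned down

**Alternative 1: Dieckmann construction of ring A, then aromatisation.**
- Disconnection: ring A is made rather than bought. After retro-aromatisation, the ring bond between the acyl-bearing carbon and an oxygenated ring carbon is cut.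
- Forward key step: methyl 15-(4-(benzyloxy)-3-methoxyphenyl)-5,7-dioxopentadecanoate A1 is treated with NaOMe. Its C6 enolate attacks the ester carbonyl and closes the six-membered ring, giving 2-(9-(4-(benzyloxy)-3-methoxyphenyl)nonanoyl)cyclohexane-1,3-dione A2. Dehydrogenation of the dione ring and debenzylation would follow.
- For: the acyl group is placed between the two oxygens by construction. Ring A needs no protecting group, and the ring-forming chemistry uses only cheap base. On these points it is stronger than the chosen route.
- Against: A1 must already contain the whole aryl-alkyl chain, so chain assembly is only moved upstream. A1 needs a regiocontrolled Claisen-type acylation. Methoxide can cleave the 1,3-dicarbonyl unit by retro-Claisen reaction in competition with cyclisation. The dehydrogenation of A2 to the aromatic level needs an oxidant such as Hg(OAc)2 or DDQ in the presence of electron-rich ring B and its benzylic C9 position.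
- Comparison: the chosen route buys both rings with the right oxygen pattern and spends its steps only on the chain, so it is shorter and its risk sits in one catalytic step.

**Alternative 2: Nickel-electrocatalytic doubly decarboxylative coupling within the chain.**
- Disconnection: the C7–C8 single bond.
- Forward key step: the N-hydroxyphthalimide esters A3 (ring A ketone with a C8 acid chain) and A4 (3-arylpropanoate of ring B) are reduced at a cathode with NiCl2(glyme) and a terpyridine ligand. Both decarboxylate and the two primary alkyl fragments join to give the tris-MOM ether A5. Mild acid would then release 11.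
- For: the sp3–sp3 bond is made at the final oxidation level. There is no alkene to saturate, no possible double-bond migration, and no hydrogenation that could threaten the ketone. On these three points it is stronger than the chosen route.
- Against: the two primary alkyl partners are nearly alike, so cross-selectivity has no structural basis and needs a large excess of one ester. A3 still requires the acylation between the oxygens of ring A, and both acids need separate activation. The aryl ketone and the phthalimide units are themselves reducible at the cathode.
- Comparison: the chosen metathesis pairs two alkenes of different class, so the selectivity comes from the substrates. The fragments are reached in one to three steps from commercial materials, and the overall count is lower.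

**Alternative 3: Aryne insertion into the carboxylic acid C–O bond.**
- Disconnection: the ring A–C1 bond and one ring A–oxygen bond, on adjacent ring carbons.
- Forward key step: CsF releases 3-(benzyloxy)benzyne A7 from the silyl triflate A6. The carboxylate of the full-chain acid A8 adds through oxygen at the aryne carbon remote from the benzyloxy group. The aryl anion next to that group attacks the carbonyl, and the four-membered intermediate opens to the ortho-hydroxyaryl ketone A9.
- For: the 2-acyl-1,3-dioxygenated arene is formed in one step, with regiochemistry set by the inductive effect of the alkoxy group. It needs no organomagnesium and no oxidation. On the ring A end it is more direct than the chosen route.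
- Against: A6 is not a catalogue compound and needs several steps. A8 contains the entire chain and must be built first, so a chain-forming step is still required. The acid is its own proton source, so simple O-arylation by protonation of the aryl anion competes with acyl transfer. The step therefore consumes the most valuable fragment in a reaction of uncertain efficiency.
- Comparison: the chosen route uses an aldehyde that already has the 2,6-dioxygenation, puts its late-stage risk on a well-precedented catalytic reaction, and needs no separate synthesis of the chain.

Key step: step 5

Assumption: isoeugenol 7 is drawn as its E isomer. The commercial E/Z mixture would serve equally, because both geometries enter the metathesis and the double bond is removed in step 6.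

## Route

Step 1
Reactants: 1 2,6-dihydroxybenzaldehyde
Product: 2 2,6-bis(benzyloxy)benzaldehyde
Conditions: BnBr (2.4 equiv), K2CO3 (3 equiv), DMF, 60 °C
Reagents that add atoms: benzyl bromide, BrCc1ccccc1
Why: Williamson ether synthesis; the two phenols are hydrogen-bonded to the formyl group and only moderately nucleophilic, so carbonate in warm DMF with a reactive benzylic bromide is used. The aldehyde has no α-hydrogen and is inert to these conditions.

Step 2
Reactants: 2 2,6-bis(benzyloxy)benzaldehyde; 3 8-bromooct-1-ene
Product: 5 rac-1-(2,6-bis(benzyloxy)phenyl)non-8-en-1-ol, via oct-7-enylmagnesium bromide 4 (not isolated)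
Conditions: 3, Mg, I2 (cat.), THF, rt to 40 °C; then 2, THF, 0 °C to rt; aq NH4Cl
Reagents that add atoms: magnesium, [Mg] (it enters intermediate 4 only and is lost on work-up)
Why: Grignard formation followed by 1,2-addition to a non-enolisable aldehyde; the ortho benzyloxy groups can chelate magnesium and guide the nucleophile to the formyl carbon, which becomes C1. The new carbinol centre is formed without control (racemate), which does not matter because step 3 removes it.

Step 3
Reactants: 5 rac-1-(2,6-bis(benzyloxy)phenyl)non-8-en-1-ol
Product: 6 1-(2,6-bis(benzyloxy)phenyl)non-8-en-1-one
Conditions: IBX (1.5 equiv), DMSO, rt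
Reagents that add atoms: none
Why: IBX oxidation of a secondary benzylic alcohol to the ketone by ligand exchange at iodine and elimination. The medium is neutral, so the electron-rich benzylic carbinol should not ionise, and the terminal alkene and benzyl ethers are not attacked at room temperature.

Step 4
Reactants: 7 (E)-isoeugenol, 2-methoxy-4-((E)-prop-1-en-1-yl)phenol
Product: 8 (E)-1-(benzyloxy)-2-methoxy-4-(prop-1-en-1-yl)benzene
Conditions: BnBr (1.2 equiv), K2CO3 (2 equiv), acetone, reflux
Reagents that add atoms: benzyl bromide, BrCc1ccccc1
Why: Williamson ether synthesis on a guaiacol-type phenol; the propenyl group is untouched by the weak base. The benzyl group prevents phenoxide binding and quinone-methide pathways in step 5 and is removed in step 6 at no extra cost.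

Step 5
Reactants: 6 1-(2,6-bis(benzyloxy)phenyl)non-8-en-1-one; 8 (E)-1-(benzyloxy)-2-methoxy-4-(prop-1-en-1-yl)benzene
Product: 9 (E)-1-(2,6-bis(benzyloxy)phenyl)-9-(4-(benzyloxy)-3-methoxyphenyl)non-8-en-1-one
Conditions: 8 (3 equiv), (H2IMes)(PCy3)Cl2Ru=CHPh (second-generation Grubbs catalyst, 5 mol %), 1,4-benzoquinone (10 mol %), CH2Cl2, 40 °C, Ar sweep
Reagents that add atoms: none
Why: Alkene cross-metathesis by the Chauvin mechanism: the ruthenium alkylidene freed from the precatalyst by loss of PCy3 adds to an alkene in a [2+2] sense, and the ruthenacyclobutane cycloreverts to a new alkylidene and a new alkene, which over both partners joins C8 of 6 to the benzylic carbon of 8 and expels propene. The closest known reaction type is the ruthenium-catalysed cross-metathesis of propenylarenes such as anethole- and isoeugenol-type ethers with terminal alkenes. No ring is closed and no stereocentre is formed; only the alkene geometry is new, the conjugated E isomer is favoured thermodynamically, and the geometry is erased in step 6. The selectivity needed is cross- over self-metathesis: the terminal alkene of 6 reacts fast and its self-metathesis product stays metathesis-active and re-enters the cycle, whereas propenylarene 8 self-couples only slowly, so an excess of cheap 8 should channel the material to 9. Removal of propene, and of the ethylene and butene from side equilibria, in the argon stream drives the exchange forward. The ketone of 6 is six methylenes from the alkene and shielded by two ortho benzyloxy groups, so it should neither chelate ruthenium nor react. 1,4-Benzoquinone is added to intercept ruthenium hydride species, because double-bond migration before metathesis would give chain-shortened homologues that could not be separated later.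

Step 6
Reactants: 9 (E)-1-(2,6-bis(benzyloxy)phenyl)-9-(4-(benzyloxy)-3-methoxyphenyl)non-8-en-1-one
Product: 11 1-(2,6-dihydroxyphenyl)-9-(4-hydroxy-3-methoxyphenyl)nonan-1-one (target), via saturated tribenzyl ether 10 (not isolated)
Conditions: H2 (1 atm), Pd/C (10 % Pd), EtOAc/MeOH, rt
Reagents that add atoms: none
Why: Heterogeneous hydrogenation of the styrenyl alkene followed by hydrogenolysis of the three aryl benzyl ethers on palladium; the methyl ether on ring B is inert. The ketone is hindered by two ortho substituents and, once deprotected, held in a strong intramolecular hydrogen bond, so it is not expected to be reduced at atmospheric pressure in a neutral solvent if the reaction is stopped when debenzylation is complete.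

## Compound list

1 | 2,6-dihydroxybenzaldehyde | O=Cc1c(O)cccc1O | starting material
2 | 2,6-bis(benzyloxy)benzaldehyde | O=Cc1c(OCc2ccccc2)cccc1OCc1ccccc1 | intermediate
3 | 8-bromooct-1-ene | C=CCCCCCCBr | starting material
4 | oct-7-enylmagnesium bromide | C=CCCCCCC[Mg]Br | intermediate
5 | rac-1-(2,6-bis(benzyloxy)phenyl)non-8-en-1-ol | C=CCCCCCCC(O)c1c(OCc2ccccc2)cccc1OCc1ccccc1 | intermediate
6 | 1-(2,6-bis(benzyloxy)phenyl)non-8-en-1-one | C=CCCCCCCC(=O)c1c(OCc2ccccc2)cccc1OCc1ccccc1 | intermediate
7 | (E)-isoeugenol, 2-methoxy-4-((E)-prop-1-en-1-yl)phenol | C/C=C/c1ccc(O)c(OC)c1 | starting material
8 | (E)-1-(benzyloxy)-2-methoxy-4-(prop-1-en-1-yl)benzene | C/C=C/c1ccc(OCc2ccccc2)c(OC)c1 | intermediate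
9 | (E)-1-(2,6-bis(benzyloxy)phenyl)-9-(4-(benzyloxy)-3-methoxyphenyl)non-8-en-1-one | COc1cc(/C=C/CCCCCCC(=O)c2c(OCc3ccccc3)cccc2OCc2ccccc2)ccc1OCc1ccccc1 | intermediate
10 | 1-(2,6-bis(benzyloxy)phenyl)-9-(4-(benzyloxy)-3-methoxyphenyl)nonan-1-one | COc1cc(CCCCCCCCC(=O)c2c(OCc3ccccc3)cccc2OCc2ccccc2)ccc1OCc1ccccc1 | intermediate
11 | 1-(2,6-dihydroxyphenyl)-9-(4-hydroxy-3-methoxyphenyl)nonan-1-one | COc1cc(CCCCCCCCC(=O)c2c(O)cccc2O)ccc1O | target

## Step count and risk

Total step count: 6. Longest linear sequence: 5 steps (steps 1, 2, 3, 5, 6); step 4 is a one-step branch that joins at step 5.

**Step 5 (key step).**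
- What may go wrong: self-metathesis of the terminal alkene of 6 may consume the more valuable partner. Double-bond migration by ruthenium hydride species may occur before coupling, with loss of a chain carbon. The catalyst may decompose before conversion is complete.
- Fallback (sets out from 6, returns at 9): the C8=C9 bond is made by carbonyl olefination instead.
  - The terminal alkene of 6 is cleaved with OsO4 (cat.), NaIO4 and 2,6-lutidine in dioxane/H2O to 8-(2,6-bis(benzyloxy)phenyl)-8-oxooctanal F1, whose aldehyde carbon is C8.
  - Separately, commercial (4-(benzyloxy)-3-methoxyphenyl)methanol F2 is heated with PPh3·HBr to give (4-(benzyloxy)-3-methoxybenzyl)triphenylphosphonium bromide F3.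
  - Deprotonation of F3 with KOtBu in THF and Wittig reaction with F1 should give 9. The semi-stabilised ylide should attack the unhindered aldehyde and not the shielded ketone.
  - The product is 9 together with its geometric isomer (Z)-1-(2,6-bis(benzyloxy)phenyl)-9-(4-(benzyloxy)-3-methoxyphenyl)non-8-en-1-one F4. Both go into step 6 unchanged.

**Step 6.**
- What may go wrong: over-reduction of the aryl ketone (to the carbinol and on to the methylene by benzylic hydrogenolysis) on prolonged exposure, or stalling of the debenzylation at the hindered ortho positions of ring A.
- Fallback (sets out from 9, returns at 11): reduction and deprotection are separated and hydrogenolysis is avoided.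
  - The alkene of 9 is reduced with diimide (2-nitrobenzenesulfonyl hydrazide, Et3N, CH2Cl2, rt), which touches neither benzyl ethers nor ketone, so that 10 is isolated.
  - The three benzyl ethers of 10 are then cleaved with BCl3 and pentamethylbenzene in CH2Cl2 at −78 °C. These conditions leave the aryl methyl ether and the ketone alone and give 11.

**Step 2.**
- What may go wrong: Wurtz-type homocoupling during formation of 4 lowers the titre. At the hindered formyl group, hydride transfer from the Grignard reagent (reduction) may compete with addition.
- Fallback (sets out from 2, with 4 from 3; returns at 6): the ring A fragment is raised to the acid level and acylated, so that carbinol 5 and step 3 are bypassed.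
  - Pinnick oxidation of 2 (NaClO2, NaH2PO4, 2-methylbut-2-ene, tBuOH/H2O) gives 2,6-bis(benzyloxy)benzoic acid F5.
  - (COCl)2 with catalytic DMF in CH2Cl2 gives 2,6-bis(benzyloxy)benzoyl chloride F6.
  - F6 is coupled with 4 under Fe(acac)3 catalysis in THF at −78 °C to give ketone 6 directly. The two ortho substituents should suppress over-addition.

## Further compounds

F1 | step 5 | 8-(2,6-bis(benzyloxy)phenyl)-8-oxooctanal | O=CCCCCCCC(=O)c1c(OCc2ccccc2)cccc1OCc1ccccc1
F2 | step 5 | (4-(benzyloxy)-3-methoxyphenyl)methanol | COc1cc(CO)ccc1OCc1ccccc1
F3 | step 5 | (4-(benzyloxy)-3-methoxybenzyl)triphenylphosphonium bromide | COc1cc(C[P+](c2ccccc2)(c2ccccc2)c2ccccc2)ccc1OCc1ccccc1.[Br-]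
F4 | step 5 | (Z)-1-(2,6-bis(benzyloxy)phenyl)-9-(4-(benzyloxy)-3-methoxyphenyl)non-8-en-1-one | COc1cc(/C=C\CCCCCCC(=O)c2c(OCc3ccccc3)cccc2OCc2ccccc2)ccc1OCc1ccccc1
F0 | step 6 | none | none
F5 | step 2 | 2,6-bis(benzyloxy)benzoic acid | O=C(O)c1c(OCc2ccccc2)cccc1OCc1ccccc1
F6 | step 2 | 2,6-bis(benzyloxy)benzoyl chloride | O=C(Cl)c1c(OCc2ccccc2)cccc1OCc1ccccc1
A1 | alternative 1 | methyl 15-(4-(benzyloxy)-3-methoxyphenyl)-5,7-dioxopentadecanoate | COC(=O)CCCC(=O)CC(=O)CCCCCCCCc1ccc(OCc2ccccc2)c(OC)c1
A2 | alternative 1 | 2-(9-(4-(benzyloxy)-3-methoxyphenyl)nonanoyl)cyclohexane-1,3-dione | O=C1CCCC(=O)C1C(=O)CCCCCCCCc1ccc(OCc2ccccc2)c(OC)c1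
A3 | alternative 2 | 1,3-dioxoisoindolin-2-yl 8-(2,6-bis(methoxymethoxy)phenyl)-8-oxooctanoate | COCOc1cccc(OCOC)c1C(=O)CCCCCCC(=O)ON1C(=O)c2ccccc2C1=O
A4 | alternative 2 | 1,3-dioxoisoindolin-2-yl 3-(3-methoxy-4-(methoxymethoxy)phenyl)propanoate | COCOc1ccc(CCC(=O)ON2C(=O)c3ccccc3C2=O)cc1OC
A5 | alternative 2 | 1-(2,6-bis(methoxymethoxy)phenyl)-9-(3-methoxy-4-(methoxymethoxy)phenyl)nonan-1-one | COCOc1ccc(CCCCCCCCC(=O)c2c(OCOC)cccc2OCOC)cc1OC
A6 | alternative 3 | 3-(benzyloxy)-2-(trimethylsilyl)phenyl trifluoromethanesulfonate | C[Si](C)(C)c1c(OCc2ccccc2)cccc1OS(=O)(=O)C(F)(F)F
A7 | alternative 3 | 3-(benzyloxy)benzyne | C1#CC(OCc2ccccc2)=CC=C1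
A8 | alternative 3 | 9-(4-(benzyloxy)-3-methoxyphenyl)nonanoic acid | COc1cc(CCCCCCCCC(=O)O)ccc1OCc1ccccc1
A9 | alternative 3 | 1-(2-(benzyloxy)-6-hydroxyphenyl)-9-(4-(benzyloxy)-3-methoxyphenyl)nonan-1-one | COc1cc(CCCCCCCCC(=O)c2c(O)cccc2OCc2ccccc2)ccc1OCc1ccccc1
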